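**Retrosynthetic overview**

1. Endgame: the oxirane comes from the C8=C9 alkene, the ester from acylation of O6–H, and O6/H5 from the C5=C6 alkene by O4-directed epoxidation and reductive opening with trivalent titanium; the C8 methyl and the C8=C9 alkene come from a C9 ketone.
2. Key disconnection: ring B (C1, C5, C6, C7, C8, C9, C10) is split into the five-carbon unit C1–C10–C9–C8–C7, held as a 1-silyloxy-1-alkenylcyclopropane (alkene C1=C10, ring C9/C8/C7), and the two-carbon unit C5–C6, an ethynyl group on the C4 carbinol. A rhodium-catalysed (5+2) cycloaddition forms C1–C5 and C6–C7, so ring A (C1–C5, closed across the C2–C3–C4 tether) and ring B form together and the quaternary C1 is created.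
3. The cyclopropane carries no C8 methyl (it is added later by methylenation of the C9 ketone). A methyl on the three-membered ring would make C9 a stereocentre; once the less substituted ring bond is cleaved, that centre and not C4 would fix the face of C1, and the remote C4 cannot control the cyclopropanation.
4. Precursor: (S)-terpinen-4-ol supplies C4 with its configuration, the isopropyl group, C1–C3, the C1 methyl, C5 and C6. Ozonolysis gives a methyl ketone (to enone, silyloxydiene, cyclopropane) and a CH2–CHO arm that becomes C≡CH with no change in carbon count (enol triflate elimination, not a homologation).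
5. Ring order: rings A and B in one step (step 9); the oxirane last (step 19).

Key step: step 9

Assumption: (S)-(+)-terpinen-4-ol is taken as available in high enantiomeric purity; atom numbers are those of the daucane skeleton (ring A = C1–C5, ring B = C1, C5–C10) and β denotes the face of the C1 methyl group.

**Route**

Step 1
Reactants: 1 (S)-terpinen-4-ol
Product: 2 triethylsilyl ether of 1
Conditions: Et3SiOTf, 2,6-lutidine, CH2Cl2, 0 °C to rt
Reagents that add atoms: triethylsilyl trifluoromethanesulfonate, CC[Si](CC)(CC)OS(=O)(=O)C(F)(F)F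
Why: Silylation of the hindered tertiary alcohol with a silyl triflate and a hindered pyridine base is standard and leaves the C4 stereocentre, which carries through to the target, untouched.

Step 2
Reactants: 2 triethylsilyl ether of 1
Product: 4 keto acetal 5-isopropyl-7,7-dimethoxy-5-(triethylsilyloxy)heptan-2-one, via keto aldehyde 3 (not isolated)
Conditions: O3, CH2Cl2/MeOH, NaHCO3, −78 °C; Me2S, −78 °C to rt; then HC(OMe)3, CeCl3·7H2O (cat.), MeOH, rt
Reagents that add atoms: ozone, [O-][O+]=O; methanol, CO; trimethyl orthoformate, COC(OC)OC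
Why: Ozonolysis of the trisubstituted ring alkene (Criegee mechanism, reductive work-up) gives the methyl ketone and the CH2–CHO arm, and lanthanide-chloride-catalysed acetalization converts only the aldehyde, so the two carbonyl groups are differentiated in one pot without touching C4.

Step 3
Reactants: 4 keto acetal; 5 diethyl [2-(methoxy(methyl)amino)-2-oxoethyl]phosphonate
Product: 6 (E)-6-isopropyl-8,8-dimethoxy-N-methoxy-N,3-dimethyl-6-(triethylsilyloxy)oct-2-enamide
Conditions: NaH, THF, 0 °C to 50 °C; chromatography
Reagents that add atoms: phosphonate 5, CCOP(=O)(CC(=O)N(C)OC)OCC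
Why: Horner–Wadsworth–Emmons olefination of the methyl ketone with the sodium salt of a stabilized phosphonate should give the trisubstituted enamide with the longer chain trans to the carbonyl group (E), the minor Z isomer being removed by chromatography.

Step 4
Reactants: 6 enamide acetal
Product: 7 (E)-6-isopropyl-N-methoxy-N,3-dimethyl-8-oxo-6-(triethylsilyloxy)oct-2-enamide
Conditions: pyridinium tosylate (cat.), acetone/H2O, 45 °C
Reagents that add atoms: water, O
Why: Mild acid-catalysed acetal hydrolysis frees the aldehyde while the hindered tertiary triethylsilyl ether and the enamide are stable to pyridinium tosylate in wet acetone.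

Step 5
Reactants: 7 enamide aldehyde
Product: 10 (E)-6-ethynyl-N-methoxy-N,3,7-trimethyl-6-(triethylsilyloxy)oct-2-enamide, via potassium enolate 8 (not isolated), via Z-enol triflate 9 (not isolated)
Conditions: KN(SiMe3)2 (1.1 equiv), THF, −78 °C; PhNTf2 (1.15 equiv); then KN(SiMe3)2 (1.5 equiv), −78 to −20 °C
Reagents that add atoms: none
Why: O-Triflation of the kinetically formed potassium enolate and anti β-elimination of triflate from the Z-enol triflate by a second portion of amide base turn CH2–CHO into C≡CH with no change in carbon count (enol triflate elimination route to alkynes), so the ethynyl group sits directly on C4 as the three-atom tether requires.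

Step 6
Reactants: 10 enyne enamide
Product: 11 ynenone (E)-7-ethynyl-4,8-dimethyl-7-(triethylsilyloxy)non-3-en-2-one
Conditions: MeMgBr (2.2 equiv), THF, −20 to 0 °C; aq. NH4Cl
Reagents that add atoms: methylmagnesium bromide, C[Mg]Br
Why: Weinreb ketone synthesis: the chelated tetrahedral magnesium adduct stops at the ketone stage and 1,2-addition to the β,β-disubstituted enamide is the normal course, the excess Grignard reagent covering any deprotonation of the alkyne.

Step 7
Reactants: 11 ynenone
Product: 12 (E)-2-(tert-butyldimethylsilyloxy)-7-ethynyl-4,8-dimethyl-7-(triethylsilyloxy)nona-1,3-diene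
Conditions: t-BuMe2SiOTf, Et3N, CH2Cl2, −78 to 0 °C
Reagents that add atoms: tert-butyldimethylsilyl trifluoromethanesulfonate, CC(C)(C)[Si](C)(C)OS(=O)(=O)C(F)(F)F
Why: Soft enolization with a silyl triflate and triethylamine removes a proton from the α' methyl group and gives the cross-conjugated 2-silyloxy-1,3-diene, as is usual for methyl enones.

Step 8
Reactants: 12 silyloxydiene
Product: 13 1-(tert-butyldimethylsilyloxy)-1-[(E)-5-ethynyl-2,6-dimethyl-5-(triethylsilyloxy)hept-1-enyl]cyclopropane
Conditions: Et2Zn, CH2I2 (1.2 equiv each), CH2Cl2, 0 °C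
Reagents that add atoms: diiodomethane, ICI
Why: Simmons–Smith cyclopropanation in the Furukawa variant picks the electron-rich, unhindered silyl enol ether double bond over the trisubstituted alkene and the alkyne, and since the new ring carries two identical CH2 groups no stereocentre arises.

Step 9
Reactants: 13 alkyne-tethered silyloxyvinylcyclopropane
Product: 14 cycloadduct, bicyclo[5.3.0]deca-5,9-diene (daucane numbering) with 1β-methyl, 4α-isopropyl, 4β-triethylsilyloxy and 9-tert-butyldimethylsilyloxy groups
Conditions: [Rh(CO)2Cl]2 (5 mol%), ClCH2CH2Cl, 0.01 M, 80 °C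
Reagents that add atoms: none
Why: Proposed new method: monovalent rhodium binds the alkyne and the alkenylcyclopropane, inserts into a C9–CH2 bond of the strained ring (helped by the silyloxy donor on C9) to give a rhodacycle with a σ-bond to C7 and an allyl unit over C9–C10–C1, the tethered alkyne then inserts at C1 (bond C1–C5) and reductive elimination joins C6 to C7. The closest known reaction type is the rhodium-catalysed intramolecular (5+2) cycloaddition of alkyne-tethered vinylcyclopropanes, together with the intermolecular (5+2) of 1-silyloxy-1-vinylcyclopropanes with alkynes, neither shown for an alkene terminus that bears two carbon substituents. Ring A closes in the 5-exo sense when the internal alkyne carbon C5 bonds to C1 across the three-atom tether C2–C3–C4, and ring B closes as a cyclohepta-1,4-diene when the eight-membered rhodacycle collapses by C6–C7 reductive elimination. The only new stereocentre, C1, is set relative to C4 during alkyne insertion: in the forming ring A the isopropyl group is expected to take the pseudo-equatorial site away from the C1 methyl and the smaller silyloxy group the pseudo-axial site syn to it, which gives the isomer with methyl and oxygen cis. The step needs this facial selectivity and the engagement of a trisubstituted alkene; the small CO and chloride ligands, the E geometry (tether in the syn position of the allyl) and the donor on C9 are meant to secure the latter, and because the cyclopropane is unsubstituted there is no regiochemical question in the ring opening and no second stereocentre that could override C4.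

Step 10
Reactants: 14 cycloadduct
Product: 15 ketone, 1β-methyl-4α-isopropyl-4β-(triethylsilyloxy)bicyclo[5.3.0]dec-5-en-9-one (daucane numbering)
Conditions: Bu4NF (1.05 equiv), AcOH (1.5 equiv), THF, −20 °C
Reagents that add atoms: none
Why: Fluoride cleaves the silyl enol ether far faster than the hindered tertiary alkyl silyl ether, and protonation of the enolate by acetic acid gives the C9 ketone (selective enol silyl ether cleavage).

Step 11
Reactants: 15 ketone
Product: 19 8-methylene ketone, via lithium enolate 16 (not isolated), via Mannich base 17 (not isolated), via methiodide 18 (not isolated)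
Conditions: LiN(i-Pr)2, THF, −78 °C; CH2=NMe2 iodide, −78 °C to rt; then MeI, MeOH, rt; then aq. NaHCO3, CH2Cl2
Reagents that add atoms: N,N-dimethylmethyleneiminium iodide, C=[N+](C)C.[I-]
Why: Kinetic deprotonation occurs at C8 because C10 is neopentylic, and the Mannich reaction of this enolate with the iminium salt followed by quaternization and E1cB loss of trimethylamine (methylenation through a Mannich base) places the future C8 methyl carbon, the C8 stereocentre of the intermediates being removed in the elimination.

Step 12
Reactants: 19 8-methylene ketone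
Product: 21 enol triflate, 4β-(triethylsilyloxy)dauca-5,8-dien-9-yl trifluoromethanesulfonate, via lithium enolate 20 (not isolated)
Conditions: LiBH(s-Bu)3 (1.05 equiv), THF, −78 °C; then N-(5-chloropyridin-2-yl)triflimide, −78 to 0 °C; aq. NH4Cl
Reagents that add atoms: N-(5-chloropyridin-2-yl)bis(trifluoromethanesulfonyl)imide, FC(F)(F)S(=O)(=O)N(c1ccc(Cl)cn1)S(=O)(=O)C(F)(F)F
Why: Conjugate hydride addition to the exocyclic enone generates the C8=C9 enolate regiospecifically, and its O-sulfonylation fixes the double bond at C8=C9 (reductive enolate formation and triflation).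

Step 13
Reactants: 21 enol triflate
Product: 22 4β-(triethylsilyloxy)dauca-5,8-diene
Conditions: Pd(OAc)2 (5 mol%), PPh3 (10 mol%), Bu3N, HCO2H, DMF, 60 °C
Reagents that add atoms: none
Why: Palladium-catalysed formate reduction of the enol triflate (oxidative addition to zerovalent palladium, formate-to-hydride exchange with loss of CO2, reductive elimination) replaces the triflate by hydrogen without moving the C8=C9 double bond.

Step 14
Reactants: 22 silyl ether diene
Product: 23 dauca-5,8-dien-4β-ol
Conditions: Bu4NF, THF, 40 °C
Reagents that add atoms: none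
Why: Fluoride-mediated desilylation frees the tertiary allylic alcohol under basic conditions, which avoids ionization of the allylic C4–O bond.

Step 15
Reactants: 23 dienol
Product: 24 5β,6β-epoxydauc-8-en-4β-ol
Conditions: VO(acac)2 (5 mol%), t-BuOOH (1.3 equiv), CH2Cl2, 0 °C to rt
Reagents that add atoms: tert-butyl hydroperoxide, CC(C)(C)OO
Why: Vanadium-catalysed hydroxyl-directed epoxidation of an allylic alcohol: the vanadate ester of O4 delivers the peroxide oxygen to the adjacent C5=C6 bond on the face of O4 (β), which sets C6 (and C5 for the moment) and leaves the unactivated C8=C9 alkene alone.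

Step 16
Reactants: 24 epoxy alcohol
Product: 25 dauc-8-ene-4β,6β-diol (5α-H)
Conditions: Cp2TiCl2 (2.5 equiv), Zn dust, THF, rt; 1,4-cyclohexadiene (10 equiv); dilute HCl work-up
Reagents that add atoms: none
Why: Reductive epoxide opening by trivalent titanium (Cp2TiCl) breaks the C5–O bond to the tertiary radical while O6 stays bound to titanium with its configuration, and hydrogen-atom transfer from 1,4-cyclohexadiene to the face opposite the bulky titanoxy group, O4 and the C1 methyl group should give H5 α, that is the trans ring fusion.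

Step 17
Reactants: 26 4-hydroxybenzoic acid
Product: 28 4-(tert-butyldimethylsilyloxy)benzoic acid, via silyl ester 27 (not isolated)
Conditions: t-BuMe2SiCl (2.2 equiv), imidazole, DMF, rt; then AcOH/THF/H2O, rt
Reagents that add atoms: tert-butyldimethylsilyl chloride, CC(C)(C)[Si](C)(C)Cl
Why: Silylation of both acidic groups and selective hydrolysis of the labile silyl ester leaves the phenol protected as its silyl ether (standard protection).

Step 18
Reactants: 25 diol; 28 4-(tert-butyldimethylsilyloxy)benzoic acid
Product: 29 4β-hydroxydauc-8-en-6β-yl 4-(tert-butyldimethylsilyloxy)benzoate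
Conditions: EDC·HCl, DMAP, CH2Cl2, rt to 40 °C
Reagents that add atoms: acid 28, CC(C)(C)[Si](C)(C)Oc1ccc(cc1)C(O)=O
Why: Steglich esterification acylates the secondary O6–H, the tertiary O4–H being inert to the acylpyridinium intermediate, and no stereocentre is touched.

Step 19
Reactants: 29 ester
Product: 30 8α,9α-epoxy-4β-hydroxydaucan-6β-yl 4-(tert-butyldimethylsilyloxy)benzoate
Conditions: mCPBA, NaHCO3, CH2Cl2, 0 °C
Reagents that add atoms: 3-chloroperoxybenzoic acid, OOC(=O)c1cccc(Cl)c1
Why: Prilezhaev epoxidation of the trisubstituted C8=C9 alkene is expected from the α face, because the β face is screened by the C1 methyl group and the O6 ester, which sets C8 and C9 as in the target.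

Step 20
Reactants: 30 epoxy ester
Product: 31 target, 8α,9α-epoxy-4β-hydroxydaucan-6β-yl 4-hydroxybenzoate
Conditions: Bu4NF (1.1 equiv), AcOH (1.2 equiv), THF, 0 °C
Reagents that add atoms: none
Why: The aryl silyl ether is cleaved by buffered fluoride within minutes at 0 °C, conditions under which the ester, the epoxide and the tertiary alcohol are stable.

**Compound list**

1 | (S)-terpinen-4-ol, (S)-1-isopropyl-4-methylcyclohex-3-en-1-ol | CC(C)[C@]1(O)CCC(C)=CC1 | starting material
2 | triethylsilyl ether of 1 | CC(C)[C@]1(O[Si](CC)(CC)CC)CCC(C)=CC1 | intermediate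
3 | keto aldehyde, 3-isopropyl-6-oxo-3-(triethylsilyloxy)heptanal, carbinol configuration as in 1 | CC(C)[C@@](O[Si](CC)(CC)CC)(CC=O)CCC(C)=O | intermediate (not isolated)
4 | keto acetal, 5-isopropyl-7,7-dimethoxy-5-(triethylsilyloxy)heptan-2-one | CC(C)[C@@](O[Si](CC)(CC)CC)(CC(OC)OC)CCC(C)=O | intermediate
5 | diethyl [2-(methoxy(methyl)amino)-2-oxoethyl]phosphonate | CCOP(=O)(CC(=O)N(C)OC)OCC | starting material
6 | (E)-6-isopropyl-8,8-dimethoxy-N-methoxy-N,3-dimethyl-6-(triethylsilyloxy)oct-2-enamide | CC(C)[C@@](O[Si](CC)(CC)CC)(CC(OC)OC)CC/C(C)=C/C(=O)N(C)OC | intermediate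
7 | (E)-6-isopropyl-N-methoxy-N,3-dimethyl-8-oxo-6-(triethylsilyloxy)oct-2-enamide | CC(C)[C@@](O[Si](CC)(CC)CC)(CC=O)CC/C(C)=C/C(=O)N(C)OC | intermediate
8 | potassium (Z)-enolate of 7 | CC(C)[C@@](O[Si](CC)(CC)CC)(/C=C\[O-])CC/C(C)=C/C(=O)N(C)OC.[K+] | intermediate (not isolated)
9 | (Z)-enol triflate of 7 | CC(C)[C@@](O[Si](CC)(CC)CC)(/C=C\OS(=O)(=O)C(F)(F)F)CC/C(C)=C/C(=O)N(C)OC | intermediate (not isolated)
10 | (E)-6-ethynyl-N-methoxy-N,3,7-trimethyl-6-(triethylsilyloxy)oct-2-enamide | CC(C)[C@@](O[Si](CC)(CC)CC)(C#C)CC/C(C)=C/C(=O)N(C)OC | intermediate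
11 | ynenone, (E)-7-ethynyl-4,8-dimethyl-7-(triethylsilyloxy)non-3-en-2-one | CC(C)[C@@](O[Si](CC)(CC)CC)(C#C)CC/C(C)=C/C(C)=O | intermediate
12 | (E)-2-(tert-butyldimethylsilyloxy)-7-ethynyl-4,8-dimethyl-7-(triethylsilyloxy)nona-1,3-diene | CC(C)[C@@](O[Si](CC)(CC)CC)(C#C)CC/C(C)=C/C(=C)O[Si](C)(C)C(C)(C)C | intermediate
13 | 1-(tert-butyldimethylsilyloxy)-1-[(E)-5-ethynyl-2,6-dimethyl-5-(triethylsilyloxy)hept-1-enyl]cyclopropane | CC(C)[C@@](O[Si](CC)(CC)CC)(C#C)CC/C(C)=C/C1(O[Si](C)(C)C(C)(C)C)CC1 | intermediate
14 | cycloadduct, 1β-methyl-4α-isopropyl-4β-(triethylsilyloxy)-9-(tert-butyldimethylsilyloxy)bicyclo[5.3.0]deca-5,9-diene (daucane numbering) | CC(C)[C@]1(O[Si](CC)(CC)CC)CC[C@]2(C)C=C(O[Si](C)(C)C(C)(C)C)CCC=C12 | intermediate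
15 | ketone, 1β-methyl-4α-isopropyl-4β-(triethylsilyloxy)bicyclo[5.3.0]dec-5-en-9-one | CC(C)[C@]1(O[Si](CC)(CC)CC)CC[C@]2(C)CC(=O)CCC=C12 | intermediate
16 | lithium C8=C9 enolate of 15 | CC(C)[C@]1(O[Si](CC)(CC)CC)CC[C@]2(C)CC([O-])=CCC=C12.[Li+] | intermediate (not isolated)
17 | Mannich base, 8-(dimethylaminomethyl) derivative of 15 (C8 epimers) | CC(C)[C@]1(O[Si](CC)(CC)CC)CC[C@]2(C)CC(=O)C(CN(C)C)CC=C12 | intermediate (not isolated)
18 | methiodide of 17 | CC(C)[C@]1(O[Si](CC)(CC)CC)CC[C@]2(C)CC(=O)C(C[N+](C)(C)C)CC=C12.[I-] | intermediate (not isolated)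
19 | 8-methylene ketone | CC(C)[C@]1(O[Si](CC)(CC)CC)CC[C@]2(C)CC(=O)C(=C)CC=C12 | intermediate
20 | lithium enolate from conjugate reduction of 19 (C8 methyl, C8=C9) | CC(C)[C@]1(O[Si](CC)(CC)CC)CC[C@]2(C)CC([O-])=C(C)CC=C12.[Li+] | intermediate (not isolated)
21 | 4β-(triethylsilyloxy)dauca-5,8-dien-9-yl trifluoromethanesulfonate | CC(C)[C@]1(O[Si](CC)(CC)CC)CC[C@]2(C)CC(OS(=O)(=O)C(F)(F)F)=C(C)CC=C12 | intermediate
22 | 4β-(triethylsilyloxy)dauca-5,8-diene | CC(C)[C@]1(O[Si](CC)(CC)CC)CC[C@]2(C)CC=C(C)CC=C12 | intermediate
23 | dauca-5,8-dien-4β-ol | CC(C)[C@]1(O)CC[C@]2(C)CC=C(C)CC=C12 | intermediate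
24 | 5β,6β-epoxydauc-8-en-4β-ol | CC(C)[C@]1(O)CC[C@]2(C)CC=C(C)C[C@H]3O[C@@]312 | intermediate
25 | dauc-8-ene-4β,6β-diol (5α-H, trans-fused) | CC(C)[C@]1(O)CC[C@]2(C)CC=C(C)C[C@@H](O)[C@H]21 | intermediate
26 | 4-hydroxybenzoic acid | O=C(O)c1ccc(O)cc1 | starting material
27 | tert-butyldimethylsilyl 4-(tert-butyldimethylsilyloxy)benzoate | CC(C)(C)[Si](C)(C)Oc1ccc(cc1)C(=O)O[Si](C)(C)C(C)(C)C | intermediate (not isolated)
28 | 4-(tert-butyldimethylsilyloxy)benzoic acid | CC(C)(C)[Si](C)(C)Oc1ccc(cc1)C(O)=O | intermediate
29 | 4β-hydroxydauc-8-en-6β-yl 4-(tert-butyldimethylsilyloxy)benzoate | CC(C)[C@]1(O)CC[C@]2(C)CC=C(C)C[C@@H](OC(=O)c3ccc(O[Si](C)(C)C(C)(C)C)cc3)[C@H]21 | intermediate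
30 | 8α,9α-epoxy-4β-hydroxydaucan-6β-yl 4-(tert-butyldimethylsilyloxy)benzoate | CC(C)[C@]1(O)CC[C@]2(C)C[C@@H]3O[C@]3(C)C[C@@H](OC(=O)c3ccc(O[Si](C)(C)C(C)(C)C)cc3)[C@H]21 | intermediate
31 | 8α,9α-epoxy-4β-hydroxydaucan-6β-yl 4-hydroxybenzoate (CNP0163817.3) | CC(C)[C@]1(O)CC[C@]2(C)C[C@@H]3O[C@]3(C)C[C@@H](OC(=O)c3ccc(O)cc3)[C@H]21 | target

**Step count and risks**

Total step count: 20. Longest linear sequence: 19 steps (steps 1–16 and 18–20, from 1); step 17 prepares the acid 28.

Steps most likely to fail:

1. Step 9 (the proposed new method). Alkyne insertion at the fully substituted allyl terminus C1 may be too slow, so that the opened cyclopropane isomerizes to acyclic dienol ethers instead of closing, and the C4 stereocentre may discriminate the two faces of C1 only weakly. The fallback closes the two rings one after the other by known reactions; it sets out from ynenone 11 and returns at ketone 15. Bu3SnH and AIBN in benzene at 80 °C should add a stannyl radical to the terminal alkyne carbon and close ring A by 5-exo attack of the C5 vinyl radical on the enone β-carbon C1 (vinyl-radical cyclization onto an enone), giving the stannylated methylenecyclopentane F1. Protodestannylation with HCl in CH2Cl2 gives the exocyclic alkene F2, at which stage C1 epimers would be separated. Kinetic deprotonation of the methyl ketone at its methyl group with LiN(i-Pr)2 at −78 °C and alkylation with allyl bromide gives the dienone F3. Ring-closing metathesis with the second-generation Hoveyda–Grubbs catalyst in toluene at 80 °C then closes ring B at C5=C6 with loss of ethylene and gives 15.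

2. Step 5. The potassium enolate may expel triethylsilanolate (E1cB) before it is triflated, or the enamide may be attacked by the amide base during the elimination. The fallback avoids any enolate; it sets out from aldehyde 7 and returns at enyne 10. Condensation with hydrazine hydrate in EtOH at 0 °C gives the hydrazone F4; iodine and tetramethylguanidine in THF convert it, with loss of N2, into the 1-iodoalkene F5 (any 1,1-diiodide converges in the next operation); KOt-Bu in THF eliminates HI and gives 10.

3. Step 16. The C5 radical may be captured by a second titanium centre and lose titanium oxide by β-elimination (return to alkene 23), or hydrogen may be delivered to the β face (cis ring fusion). The fallback installs H5 and O6 by hydroboration instead; it sets out from enol triflate 21 and returns at diol 25. BH3·THF followed by NaBO3 should hydroborate C5=C6, the only nucleophilic alkene in 21, from the α face (anti to the C1 methyl and the O4 silyl ether) and give the 6α-alcohol F6 with H5 α. Oxidation with the Dess–Martin periodinane gives the ketone F7, and NaBH4 with CeCl3 is expected to deliver hydride from the α face to give the 6β-alcohol F8. Palladium-catalysed formate reduction as in step 13 gives the silyl ether F9, and Bu4NF removes the silyl group to give 25.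

Further compounds
F1 | step 9 | stannylated methylenecyclopentane, ring A with C1 methyl, C1 acetonyl, C4 isopropyl, C4 triethylsilyloxy, C5=CH–SnBu3 | CC(C)[C@]1(O[Si](CC)(CC)CC)CC[C@](C)(CC(C)=O)C1=C[Sn](CCCC)(CCCC)CCCC
F2 | step 9 | exocyclic alkene, destannylated F1 | CC(C)[C@]1(O[Si](CC)(CC)CC)CC[C@](C)(CC(C)=O)C1=C
F3 | step 9 | dienone, F2 allylated at the ketone methyl group | CC(C)[C@]1(O[Si](CC)(CC)CC)CC[C@](C)(CC(=O)CCC=C)C1=C
F4 | step 5 | hydrazone of aldehyde 7 | CC(C)[C@@](O[Si](CC)(CC)CC)(CC=NN)CC/C(C)=C/C(=O)N(C)OC
F5 | step 5 | 1-iodoalkene from F4 | CC(C)[C@@](O[Si](CC)(CC)CC)(C=CI)CC/C(C)=C/C(=O)N(C)OC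
F6 | step 16 | 6α-alcohol, 6α-hydroxy-4β-(triethylsilyloxy)dauc-8-en-9-yl triflate (5α-H) | CC(C)[C@]1(O[Si](CC)(CC)CC)CC[C@]2(C)CC(OS(=O)(=O)C(F)(F)F)=C(C)C[C@H](O)[C@H]21
F7 | step 16 | ketone, 6-oxo-4β-(triethylsilyloxy)dauc-8-en-9-yl triflate | CC(C)[C@]1(O[Si](CC)(CC)CC)CC[C@]2(C)CC(OS(=O)(=O)C(F)(F)F)=C(C)CC(=O)[C@H]21
F8 | step 16 | 6β-alcohol, 6β-hydroxy-4β-(triethylsilyloxy)dauc-8-en-9-yl triflate | CC(C)[C@]1(O[Si](CC)(CC)CC)CC[C@]2(C)CC(OS(=O)(=O)C(F)(F)F)=C(C)C[C@@H](O)[C@H]21
F9 | step 16 | silyl ether, 4β-(triethylsilyloxy)dauc-8-en-6β-ol | CC(C)[C@]1(O[Si](CC)(CC)CC)CC[C@]2(C)CC=C(C)C[C@@H](O)[C@H]21
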